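**Retrosynthetic overview**
1. Target 9 ⇐ enal 8 (aldehyde to acid) ⇐ exocyclic alkene 5 by C17–O bond formation with singlet oxygen; the alkene moves to C7=C8.
2. 5 ⇐ saturated diacetate 4 by loss of the tertiary 8α-acetate; 4 ⇐ (13E)-allylic acetate 3 by asymmetric hydrogenation, which sets C13.
3. Key disconnection: the C15–O bond of 3, made from sclareol diacetate 2 by a 1,3-acetate shift that turns the 13R carbinol centre into the 13E alkene (the proposed new step).
4. 2 ⇐ (−)-sclareol 1. No ring is formed in the route: rings A and B and the C5, C9 and C10 centres come with sclareol, and no C–C bond is made.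

Assumption: labdane names refer to the normal (sclareol) series (H5α, H9α, C20 methyl β), and L1 is used as a single antipode on the understanding that one control run with its mirror image fixes which antipode is matched.

Ligands: L1 = 2,2′-(propane-2,2-diyl)bis(4-tert-butyl-4,5-dihydro-1,3-oxazole), C2-symmetric isomer. L2 = 2-phenyl-6,7-dihydro-5H-cyclopenta[b]pyridin-7-yl di-o-tolylphosphinite, single enantiomer, the one whose iridium complex reduces geranyl acetate to (S)-citronellyl acetate.

**Step 1**
Reactants: 1 (−)-sclareol, (13R)-labd-14-ene-8α,13-diol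
Product: 2 sclareol diacetate, (13R)-labd-14-ene-8α,13-diyl diacetate
Conditions: AcCl (4 equiv), N,N-dimethylaniline (5 equiv), CH2Cl2, 0 °C to rt
Reagents that add atoms: acetyl chloride, CC(=O)Cl
Why: O-acylation of both tertiary alcohols by the small acyl chloride with a weak amine base that does not ionise the allylic C13–O bond; no stereocentre is touched, and the 8-acetate blocks the hydroxyl that would otherwise close to a manoyl-oxide ring in step 2.

**Step 2**
Reactants: 2 sclareol diacetate
Product: 3 (13E)-labd-13-ene-8α,15-diyl diacetate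
Conditions: PdCl2(L1) (5 mol %; the L1 enantiomer that gives 13E), AgBF4 (5 mol %), 2,6-di-tert-butyl-4-methylpyridine (10 mol %), THF, 0 °C to rt, stopped at full conversion of 2
Reagents that add atoms: none
Why: Proposed new method: a cyclisation-induced 1,3-acetate shift in which a chiral cationic chloro(bisoxazoline) complex of divalent palladium chooses the π-face of the vinyl group; bound to the C14 Si face, the metal lets the ester carbonyl oxygen add anti to C15 from the Re side (six-membered 1,3-dioxan-2-ylium, Pd–C14 σ-bond), and because the 13R centre then holds its methyl syn to C15, the anti C13–O/C14–Pd scission can give only the 13E alkene (the other face would give 13Z), so the C15–O bond is made and the point chirality of C13 is converted into alkene geometry; the closest known reactions are the PdCl2(MeCN)2-catalysed allylic acetate transposition, which is suprafacial but for which I expect only modest E/Z control with this tertiary vinyl carbinol acetate, and the face-selective allylic imidate rearrangements run with chiral palladacycles.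

**Step 3**
Reactants: 3 (13E)-labd-13-ene-8α,15-diyl diacetate
Product: 4 (13S)-labdane-8α,15-diyl diacetate
Conditions: [Ir(C8H12)(L2)][B(C6H3(CF3)2)4] (1 mol %), H2 (50 bar), CH2Cl2, rt
Reagents that add atoms: none
Why: Iridium-catalysed asymmetric hydrogenation of an all-alkyl trisubstituted alkene; the N,P-ligated catalyst adds H2 to the C13 Re face of the E alkene (the local environment is that of geranyl acetate), which sets 13S, and both acetates are inert.

**Step 4**
Reactants: 4 (13S)-labdane-8α,15-diyl diacetate
Product: 5 (13S)-labd-8(17)-en-15-yl acetate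
Conditions: 2,4,6-collidine, reflux (171 °C), 12 h; then AgNO3–SiO2 chromatography
Reagents that add atoms: none
Why: Thermal syn-elimination of a tertiary acetate (ester pyrolysis, Ei), helped by relief of the C17/C20 diaxial strain; the equatorial 8α-acetate finds a fully syn-coplanar β-hydrogen only on the freely rotating C17 methyl, so the exocyclic alkene is expected as the main isomer, collidine buffers the acetic acid against alkene migration, and the primary acetate does not eliminate at this temperature.

**Step 5**
Reactants: 5 (13S)-labd-8(17)-en-15-yl acetate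
Product: 8 (13S)-17-oxolabd-7-en-15-yl acetate, via 17-hydroperoxide 6 (not isolated), via 17-peracetate 7 (not isolated)
Conditions: O2, tetraphenylporphyrin (0.5 mol %), white LED, Ac2O (1.5 equiv), pyridine (2 equiv), DMAP (5 mol %), CH2Cl2, 0 °C
Reagents that add atoms: dioxygen, O=O; acetic anhydride, CC(=O)OC(C)=O (its acetyl group is kept only in 7, not in 8)
Why: Schenck ene reaction followed by Kornblum–DeLaMare-type dehydration; singlet oxygen bonds to C17 from the α face (the β face is screened by the axial C20 methyl) while taking the axial H7α, which forms the C17–O bond and moves the alkene to C7=C8, and the primary allylic hydroperoxide 6 is acetylated in situ to 7, which loses acetic acid to the conjugated aldehyde, itself inert to singlet oxygen.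

**Step 6**
Reactants: 8 (13S)-17-oxolabd-7-en-15-yl acetate
Product: 9 (13S)-15-acetoxylabd-7-en-17-oic acid
Conditions: NaClO2, NaH2PO4, 2-methyl-2-butene, t-BuOH–H2O, 0 °C to rt
Reagents that add atoms: sodium chlorite, [Na+].[O-]Cl=O
Why: Pinnick oxidation; chlorous acid takes the conjugated aldehyde to the acid without touching the trisubstituted alkene, the acetate or the C9 centre, and 2-methyl-2-butene removes the hypochlorous acid.

**Compound list**
1 | (−)-sclareol, (13R)-labd-14-ene-8α,13-diol | C=C[C@](C)(O)CC[C@H]1[C@](C)(O)CC[C@H]2C(C)(C)CCC[C@]12C | starting material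
2 | sclareol diacetate, (13R)-labd-14-ene-8α,13-diyl diacetate | C=C[C@](C)(OC(C)=O)CC[C@H]1[C@](C)(OC(C)=O)CC[C@H]2C(C)(C)CCC[C@]12C | intermediate
3 | (13E)-labd-13-ene-8α,15-diyl diacetate | CC(=O)OC/C=C(\C)CC[C@H]1[C@](C)(OC(C)=O)CC[C@H]2C(C)(C)CCC[C@]12C | intermediate
4 | (13S)-labdane-8α,15-diyl diacetate | CC(=O)OCC[C@@H](C)CC[C@H]1[C@](C)(OC(C)=O)CC[C@H]2C(C)(C)CCC[C@]12C | intermediate
5 | (13S)-labd-8(17)-en-15-yl acetate | CC(=O)OCC[C@@H](C)CC[C@H]1C(=C)CC[C@H]2C(C)(C)CCC[C@]12C | intermediate
6 | (13S)-17-hydroperoxylabd-7-en-15-yl acetate | CC(=O)OCC[C@@H](C)CC[C@H]1C(COO)=CC[C@H]2C(C)(C)CCC[C@]12C | intermediate (not isolated)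
7 | (13S)-17-(acetylperoxy)labd-7-en-15-yl acetate | CC(=O)OCC[C@@H](C)CC[C@H]1C(COOC(C)=O)=CC[C@H]2C(C)(C)CCC[C@]12C | intermediate (not isolated)
8 | (13S)-17-oxolabd-7-en-15-yl acetate | CC(=O)OCC[C@@H](C)CC[C@H]1C(C=O)=CC[C@H]2C(C)(C)CCC[C@]12C | intermediate
9 | (13S)-15-acetoxylabd-7-en-17-oic acid | CC(=O)OCC[C@@H](C)CC[C@H]1C(C(=O)O)=CC[C@H]2C(C)(C)CCC[C@]12C | target

**Step count and risks**
Total steps: 6. Longest linear sequence: 6 (1 → 9).

The three steps most likely to fail are 2, 4 and 5.

Step 2 (the proposed new step). The catalyst may not turn over, may ionise the tertiary allylic acetate to dienes, or may not control the face; the run must also be stopped before the product re-equilibrates to the thermodynamic E/Z mixture. The built-in test is that the mirror-image ligand should give mainly the 13Z isomer. The fallback sets out from 2 and comes back at 4, uses known chemistry only, and replaces geometry control by a reduction that does not depend on geometry. PdCl2(MeCN)2 (5 mol %) in THF moves the acetate without the chiral ligand and gives 3 together with (13Z)-labd-13-ene-8α,15-diyl diacetate F1; the mixture is not separated. K2CO3 in MeOH cleaves only the primary allylic acetate and gives 8α-acetoxylabd-13-en-15-ol F2 (13E/13Z mixture). MnO2 in CH2Cl2 gives 8α-acetoxylabd-13-en-15-al F3 (13E/13Z mixture). An iminium-catalysed transfer hydrogenation follows, with the Hantzsch ester and 2-tert-butyl-3-methylimidazolidin-4-one trichloroacetate (the antipode that turns citral into (S)-citronellal) in CHCl3 at −30 °C. Both enal isomers pass through the same equilibrating iminium ion, and the product is (13S)-8α-acetoxylabdan-15-al F4. NaBH4 in MeOH gives (13S)-8α-acetoxylabdan-15-ol F5, and Ac2O/pyridine returns 4.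

Step 4. The thermolysis may give too much of the endocyclic 7-ene and 8-ene, since the ring hydrogens are gauche to the acetate and not out of reach. The fallback sets out from 4 and comes back at 5, and changes the mechanism from syn-elimination of the ester to anti-elimination of the alcohol. LiAlH4 in THF removes both acetyl groups and gives (13S)-labdane-8α,15-diol F6. Ac2O/pyridine at 0 °C acetylates only the primary hydroxyl and gives (13S)-8α-hydroxylabdan-15-yl acetate F7. SOCl2/pyridine in CH2Cl2 at −78 °C forms the chlorosulfite, which eliminates by E2; an equatorial leaving group on the chair has no anti-periplanar ring hydrogen, so only the C17 methyl can supply the proton, and 5 results.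

Step 5. A 1,1-disubstituted alkene reacts slowly with singlet oxygen, and abstraction of the tertiary H9α instead of H7α would give the 8(9)-ene aldehyde. The fallback sets out from 5 and comes back at 8, and oxidises the methyl group of the endocyclic isomer instead. CoCl(L3) (2 mol %; L3 = N,N′-bis(3,5-di-tert-butylsalicylidene)cyclohexane-1,2-diaminate) with PhSiH3 (4 mol %) in benzene at rt isomerises 5 by hydrogen-atom transfer to (13S)-labd-7-en-15-yl acetate F8; the cobalt takes the accessible C7 hydrogen in preference to the hindered C9–H. Riley oxidation (SeO2 0.5 equiv, t-BuOOH, CH2Cl2, rt) attacks the C17 methyl on the more substituted alkene carbon by ene reaction and [2,3] shift and gives (13S)-17-hydroxylabd-7-en-15-yl acetate F9, accompanied by some 8. MnO2 in CH2Cl2 completes the oxidation to 8. The same two operations also use up any F8 that step 4 gives as a by-product.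

**Further compounds**
F1 | step 2 | (13Z)-labd-13-ene-8α,15-diyl diacetate | CC(=O)OC/C=C(/C)CC[C@H]1[C@](C)(OC(C)=O)CC[C@H]2C(C)(C)CCC[C@]12C
F2 | step 2 | 8α-acetoxylabd-13-en-15-ol (13E/13Z mixture) | OCC=C(C)CC[C@H]1[C@](C)(OC(C)=O)CC[C@H]2C(C)(C)CCC[C@]12C
F3 | step 2 | 8α-acetoxylabd-13-en-15-al (13E/13Z mixture) | O=CC=C(C)CC[C@H]1[C@](C)(OC(C)=O)CC[C@H]2C(C)(C)CCC[C@]12C
F4 | step 2 | (13S)-8α-acetoxylabdan-15-al | O=CC[C@@H](C)CC[C@H]1[C@](C)(OC(C)=O)CC[C@H]2C(C)(C)CCC[C@]12C
F5 | step 2 | (13S)-8α-acetoxylabdan-15-ol | OCC[C@@H](C)CC[C@H]1[C@](C)(OC(C)=O)CC[C@H]2C(C)(C)CCC[C@]12C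
F6 | step 4 | (13S)-labdane-8α,15-diol | OCC[C@@H](C)CC[C@H]1[C@](C)(O)CC[C@H]2C(C)(C)CCC[C@]12C
F7 | step 4 | (13S)-8α-hydroxylabdan-15-yl acetate | CC(=O)OCC[C@@H](C)CC[C@H]1[C@](C)(O)CC[C@H]2C(C)(C)CCC[C@]12C
F8 | step 5 | (13S)-labd-7-en-15-yl acetate | CC(=O)OCC[C@@H](C)CC[C@H]1C(C)=CC[C@H]2C(C)(C)CCC[C@]12C
F9 | step 5 | (13S)-17-hydroxylabd-7-en-15-yl acetate | CC(=O)OCC[C@@H](C)CC[C@H]1C(CO)=CC[C@H]2C(C)(C)CCC[C@]12C
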